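**Plan**

1. Numbering: ring A is C1–C5 plus C10, ring B is C5–C10. C4 carries CH3 and the ester carbon C18, C5 is the ring-fusion CH, C1=C10 is the ring-fusion alkene, C8 is CH(CH3), and C9 is the quaternary carbon with CH3 and the side chain C11–C15.
2. Retrosynthesis cuts, in order: the C15–O cinnamate ester (Z-alkene from an alkyne); C4–C5 of ring A together with a C1–O lactone bond; C4–CH3 and C1–C10; then C13=C14, C9–C11 and C8–CH3.
3. Enabling feature: in ring A the array C18(=O)–C4–C5–C10=C1 is a γ,δ-unsaturated acid, the pattern an ester-enolate Claisen rearrangement leaves behind. Tying C1 to the carboxyl oxygen gives a six-membered lactone (C18, C4, C3, C2, C1, O) whose ketene acetal can only contract to ring A.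
4. Forward order: ring B from 2-methylcyclohex-2-en-1-one (conjugate methylation, Michael addition, olefination), the acyl chain on C10 through an alkenyllithium, the δ-lactone, ring A by ring contraction, and last the two esters.
5. Stereochemistry: C8 from a copper-catalysed asymmetric conjugate addition, C9 by attack anti to the C8 methyl, C1 by CBS reduction, C4 and C5 relayed from C1 through a boat transition state; 13E from the Horner–Wadsworth–Emmons step, the Z-cinnamate from Lindlar hydrogenation.

Key step: step 12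

**Remarks on the chemistry**

- Lactone 21 is carried as both C4 epimers (written 3RS, centre left open in the SMILES) because C4 becomes planar in ketene acetal 23. The ring carbinol of 9 and 10 (1RS) is likewise a mixture that is reoxidised in step 6.
- The phosphoramidite enantiomer in step 1 is the one that gives the 3R adduct (same sense as (R)-3-methylcyclohexanone). The (S)-oxazaborolidine in step 10 is assigned on the standard model with the cyclohexenyl group as the large substituent.
- Shorthand: B* = (5R,6S)-6-{(3E)-5-[(tert-butyldiphenylsilyl)oxy]-3-methylpent-3-en-1-yl}-5,6-dimethylcyclohex-1-en-1-yl, the ring-B group attached through C10.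

**Route**

Step 1
Reactants: 1 2-methylcyclohex-2-en-1-one
Product: 3 trimethyl{[(3R)-2,3-dimethylcyclohex-1-en-1-yl]oxy}silane, via aluminium enolate 2 (not isolated)
Conditions: Me3Al, Cu(O2CC4H3S) (copper thiophene-2-carboxylate, monovalent copper, cat.), BINOL-derived phosphoramidite (cat.), Et2O, −30 °C; then Me3SiOTf, −30 to 0 °C; Et3N quench
Reagents that add atoms: trimethylaluminium, C[Al](C)C; trimethylsilyl trifluoromethanesulfonate, C[Si](C)(C)OS(=O)(=O)C(F)(F)F
Why: Copper-catalysed asymmetric conjugate addition of Me3Al to a cyclic enone should set C8 (3R) under ligand control, and O-silylation of the regiodefined aluminium enolate 2 fixes the enol ether position for the next step.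

Step 2
Reactants: 3 trimethyl{[(3R)-2,3-dimethylcyclohex-1-en-1-yl]oxy}silane; 4 methyl vinyl ketone
Product: 5 (2S,3R)-2,3-dimethyl-2-(3-oxobutyl)cyclohexan-1-one
Conditions: BF3·OEt2, i-PrOH, MeNO2, −20 °C
Reagents that add atoms: methyl vinyl ketone (compound 4), CC(=O)C=C
Why: In this Mukaiyama–Michael addition the BF3-activated enone is attacked by the tetrasubstituted silyl enol ether on the face anti to the pseudoaxial C8 methyl, which should create quaternary C9 with the two methyls cis, the alcohol taking up the silyl group.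

Step 3
Reactants: 5 (2S,3R)-2,3-dimethyl-2-(3-oxobutyl)cyclohexan-1-one; 6 triethyl phosphonoacetate
Product: 8 ethyl (2E)-5-[(1S,2R)-1,2-dimethyl-6-oxocyclohexyl]-3-methylpent-2-enoate, via phosphonate carbanion 7 (not isolated)
Conditions: NaH, THF, 0 °C to rt
Reagents that add atoms: triethyl phosphonoacetate (compound 6), CCOC(=O)CP(=O)(OCC)OCC
Why: The Horner–Wadsworth–Emmons olefination should take place only at the unhindered methyl ketone (the ring ketone is flanked by quaternary C9) and favour the E-enoate, a minor Z isomer being removable by chromatography.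

Step 4
Reactants: 8 ethyl (2E)-5-[(1S,2R)-1,2-dimethyl-6-oxocyclohexyl]-3-methylpent-2-enoate
Product: 9 (1RS,2S,3R)-2-[(3E)-5-hydroxy-3-methylpent-3-en-1-yl]-2,3-dimethylcyclohexan-1-ol
Conditions: i-Bu2AlH (excess), CH2Cl2, −78 to 0 °C; aq. Rochelle salt
Reagents that add atoms: none
Why: i-Bu2AlH reduces the enoate by 1,2-addition to the allylic alcohol without touching the C=C bond and reduces the ring ketone as well, the carbinol mixture being irrelevant because that centre is reoxidised in step 6.

Step 5
Reactants: 9 (1RS,2S,3R)-2-[(3E)-5-hydroxy-3-methylpent-3-en-1-yl]-2,3-dimethylcyclohexan-1-ol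
Product: 10 (1RS,2S,3R)-2-{(3E)-5-[(tert-butyldiphenylsilyl)oxy]-3-methylpent-3-en-1-yl}-2,3-dimethylcyclohexan-1-ol
Conditions: t-BuPh2SiCl (1.05 equiv), imidazole, CH2Cl2, 0 °C
Reagents that add atoms: tert-butyl(chloro)diphenylsilane, CC(C)(C)[Si](Cl)(c1ccccc1)c1ccccc1
Why: Silylation with the bulky chlorosilane should be selective for the primary allylic hydroxyl over the secondary hydroxyl next to the quaternary carbon.

Step 6
Reactants: 10 (1RS,2S,3R)-2-{(3E)-5-[(tert-butyldiphenylsilyl)oxy]-3-methylpent-3-en-1-yl}-2,3-dimethylcyclohexan-1-ol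
Product: 11 (2S,3R)-2-{(3E)-5-[(tert-butyldiphenylsilyl)oxy]-3-methylpent-3-en-1-yl}-2,3-dimethylcyclohexan-1-one
Conditions: Dess–Martin periodinane, CH2Cl2, rt
Reagents that add atoms: none
Why: Dess–Martin oxidation returns the ring ketone under near-neutral conditions that leave the allylic silyl ether, the trisubstituted alkene and the non-epimerisable C8 and C9 centres untouched.

Step 7
Reactants: 11 (2S,3R)-2-{(3E)-5-[(tert-butyldiphenylsilyl)oxy]-3-methylpent-3-en-1-yl}-2,3-dimethylcyclohexan-1-one; 12 2,4,6-tri(propan-2-yl)benzenesulfonohydrazide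
Product: 13 N'-[(1E,2S,3R)-2-{(3E)-5-[(tert-butyldiphenylsilyl)oxy]-3-methylpent-3-en-1-yl}-2,3-dimethylcyclohexylidene]-2,4,6-tri(propan-2-yl)benzenesulfonohydrazide
Conditions: THF, HCl (cat.), rt
Reagents that add atoms: 2,4,6-tri(propan-2-yl)benzenesulfonohydrazide (compound 12), CC(C)c1cc(C(C)C)c(c(c1)C(C)C)S(=O)(=O)NN
Why: Acid-catalysed condensation of the ketone with the arenesulfonyl hydrazide should give the E hydrazone with the N–N bond turned away from quaternary C9, the geometry the Shapiro reaction needs.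

Step 8
Reactants: 13 the E trisylhydrazone of ketone 11; 14 glutaric anhydride
Product: 16 5-oxo-5-B*-pentanoic acid, via alkenyllithium 15 (not isolated)
Conditions: n-BuLi (2.2 equiv), THF, −78 to 0 °C; then cannulated into glutaric anhydride (excess), THF, −78 °C; dilute aq. HCl
Reagents that add atoms: glutaric anhydride (compound 14), O=C1CCCC(=O)O1
Why: In this Shapiro reaction double deprotonation (N–H, then the only α-CH2, C5) and loss of sulfinate and N2 give alkenyllithium 15 regiospecifically with the C10=C5 double bond, and its addition to the symmetrical anhydride stops at the keto carboxylate, so C1–C10 forms without a regiochemical issue.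

Step 9
Reactants: 16 5-oxo-5-B*-pentanoic acid
Product: 17 methyl 5-oxo-5-B*-pentanoate
Conditions: MeI, K2CO3, DMF, rt
Reagents that add atoms: iodomethane, CI
Why: O-Alkylation of the carboxylate masks the acid, which would otherwise consume the borane in step 10, and K2CO3 is too weak to enolise the ketone.

Step 10
Reactants: 17 methyl 5-oxo-5-B*-pentanoate
Product: 19 (6R)-6-B*-oxan-2-one, via hydroxy ester 18 (not isolated)
Conditions: (S)-2-methyl-CBS-oxazaborolidine (20 mol%), catecholborane, toluene, −78 °C; MeOH; then PPTS (cat.), toluene, 50 °C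
Reagents that add atoms: none
Why: In this Corey–Bakshi–Shibata reduction the (S)-oxazaborolidine, with the bulky cyclohexenyl group as the large substituent, should deliver hydride by 1,2-addition to give the 1R allylic alcohol 18, and mild acid then closes the δ-lactone by transesterification without ionising the allylic C–O bond.

Step 11
Reactants: 19 (6R)-6-B*-oxan-2-one
Product: 21 (3RS,6R)-3-methyl-6-B*-oxan-2-one, via lithium enolate 20 (not isolated)
Conditions: LiN(i-Pr)2 (1.05 equiv), THF, −78 °C; MeI, DMPU, −78 to −40 °C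
Reagents that add atoms: iodomethane, CI
Why: Alkylation of the lactone enolate (C4 is the only enolisable position) with MeI installs the C4 methyl, and the configuration of this centre does not matter because it is planarised in the next step.

Step 12
Reactants: 21 (3RS,6R)-3-methyl-6-B*-oxan-2-one
Product: 25 (1S,5S,6R,8aR)-5-{(3E)-5-[(tert-butyldiphenylsilyl)oxy]-3-methylpent-3-en-1-yl}-1,5,6-trimethyl-1,2,3,5,6,7,8,8a-octahydronaphthalene-1-carboxylic acid, via lithium enolate 22 (not isolated), via silyl ketene acetal 23 (not isolated), via trimethylsilyl ester 24 (not isolated)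
Conditions: LiN(i-Pr)2, THF, −78 °C; Me3SiCl/Et3N, −78 °C to rt; toluene, 100 °C; then dilute aq. HCl, THF, rt
Reagents that add atoms: none
Why: LiN(i-Pr)2 removes H4 to give enolate 22, O-silylation gives the endocyclic ketene acetal 23 (C3 and the ring oxygen held cis by the ring), and on heating a concerted suprafacial [3,3] shift across C4=C18–O–C1–C10=C5 forms C4–C5, breaks C1–O and moves the alkene to C1=C10, leaving silyl ester 24 that is hydrolysed to 25. The closest known reaction type is the Ireland–Claisen ring contraction of alkenyl-substituted lactone silyl ketene acetals to cycloalkene carboxylic acids. Ring A closes in a sigmatropic mode: the C2–C3 tether already joins the termini C1 and C4, so the six-membered lactone contracts to the six-membered carbocycle C4–C3–C2–C1–C10–C5 through a boat-like, bicyclo[2.2.2]octane-shaped transition state, a chair being out of reach of the two-carbon tether. C5 is controlled by the C1 carbinol, since the new bond must form on the alkene face from which the C1–O bond departs, which for 1R is the face anti to the pseudoaxial C9 methyl and gives 5R. C4 is controlled by the ring-fixed ketene acetal geometry within the same boat, which places the carboxyl trans to H5 (4S), so both C4 epimers of 21 converge. The step needs site-selective enolisation, O-silylation and a rearrangement that outruns ketene acetal decay: C4–H is the only enolisable position, the side-chain alcohol is a base-stable silyl ether, the allylic C–O cleavage can place the alkene only at C1=C10, and the small trimethylsilyl group limits contact with the C9 substituents.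

Step 13
Reactants: 25 the octahydronaphthalene-1-carboxylic acid from step 12
Product: 26 methyl (1S,5S,6R,8aR)-5-{(3E)-5-[(tert-butyldiphenylsilyl)oxy]-3-methylpent-3-en-1-yl}-1,5,6-trimethyl-1,2,3,5,6,7,8,8a-octahydronaphthalene-1-carboxylate
Conditions: MeI, K2CO3, DMF, rt
Reagents that add atoms: iodomethane, CI
Why: Carboxylate O-alkylation with MeI is insensitive to the steric hindrance around quaternary C4 that would slow an acid-catalysed esterification.

Step 14
Reactants: 26 the silyl-protected methyl ester
Product: 27 methyl (1S,5S,6R,8aR)-5-[(3E)-5-hydroxy-3-methylpent-3-en-1-yl]-1,5,6-trimethyl-1,2,3,5,6,7,8,8a-octahydronaphthalene-1-carboxylate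
Conditions: Bu4NF, THF, 0 °C to rt
Reagents that add atoms: none
Why: Fluoride cleaves the Si–O bond of the silyl ether, and the hindered methyl ester on quaternary C4 should not be attacked.

Step 15
Reactants: 27 the allylic alcohol; 28 3-phenylprop-2-ynoic acid
Product: 29 methyl (1S,5S,6R,8aR)-1,5,6-trimethyl-5-{(3E)-3-methyl-5-[(3-phenylprop-2-ynoyl)oxy]pent-3-en-1-yl}-1,2,3,5,6,7,8,8a-octahydronaphthalene-1-carboxylate
Conditions: DCC, DMAP (cat.), CH2Cl2, 0 °C
Reagents that add atoms: 3-phenylprop-2-ynoic acid (compound 28), OC(=O)C#Cc1ccccc1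
Why: Steglich esterification of the primary allylic alcohol with the alkynoic acid proceeds through the O-acylisourea and the acylpyridinium ion.

Step 16
Reactants: 29 the phenylpropiolate ester
Product: 30 methyl (1S,5S,6R,8aR)-1,5,6-trimethyl-5-{(3E)-3-methyl-5-[(2Z)-3-phenylprop-2-enoyl]oxypent-3-en-1-yl}-1,2,3,5,6,7,8,8a-octahydronaphthalene-1-carboxylate (target)
Conditions: H2 (1 atm), Pd/CaCO3 poisoned with Pb(OAc)2 (Lindlar catalyst), quinoline, EtOAc, rt
Reagents that add atoms: none
Why: Lindlar semihydrogenation adds H2 syn to the alkyne to give the Z-cinnamate and should spare the two trisubstituted alkenes and the allylic ester.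

**Compound list**

1 | 2-methylcyclohex-2-en-1-one | CC1=CCCCC1=O | starting material
2 | dimethylaluminium (3R)-2,3-dimethylcyclohex-1-en-1-olate | C[Al](C)OC1=C(C)[C@H](C)CCC1 | intermediate
3 | trimethyl{[(3R)-2,3-dimethylcyclohex-1-en-1-yl]oxy}silane | C[Si](C)(C)OC1=C(C)[C@H](C)CCC1 | intermediate
4 | methyl vinyl ketone (but-3-en-2-one) | CC(=O)C=C | starting material
5 | (2S,3R)-2,3-dimethyl-2-(3-oxobutyl)cyclohexan-1-one | O=C1CCC[C@@H](C)[C@]1(C)CCC(C)=O | intermediate
6 | triethyl phosphonoacetate | CCOC(=O)CP(=O)(OCC)OCC | starting material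
7 | sodium salt of triethyl phosphonoacetate (phosphonate carbanion) | CCOC(=O)[CH-]P(=O)(OCC)OCC.[Na+] | intermediate
8 | ethyl (2E)-5-[(1S,2R)-1,2-dimethyl-6-oxocyclohexyl]-3-methylpent-2-enoate | O=C1CCC[C@@H](C)[C@]1(C)CC/C(C)=C/C(=O)OCC | intermediate
9 | (1RS,2S,3R)-2-[(3E)-5-hydroxy-3-methylpent-3-en-1-yl]-2,3-dimethylcyclohexan-1-ol | OC1CCC[C@@H](C)[C@]1(C)CC/C(C)=C/CO | intermediate
10 | (1RS,2S,3R)-2-{(3E)-5-[(tert-butyldiphenylsilyl)oxy]-3-methylpent-3-en-1-yl}-2,3-dimethylcyclohexan-1-ol | OC1CCC[C@@H](C)[C@]1(C)CC/C(C)=C/CO[Si](c2ccccc2)(c3ccccc3)C(C)(C)C | intermediate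
11 | (2S,3R)-2-{(3E)-5-[(tert-butyldiphenylsilyl)oxy]-3-methylpent-3-en-1-yl}-2,3-dimethylcyclohexan-1-one | O=C1CCC[C@@H](C)[C@]1(C)CC/C(C)=C/CO[Si](c2ccccc2)(c3ccccc3)C(C)(C)C | intermediate
12 | 2,4,6-tri(propan-2-yl)benzenesulfonohydrazide | CC(C)c1cc(C(C)C)c(c(c1)C(C)C)S(=O)(=O)NN | starting material
13 | E trisylhydrazone of 11 | CC(C)c1cc(C(C)C)c(c(c1)C(C)C)S(=O)(=O)N/N=C2\CCC[C@@H](C)[C@]2(C)CC/C(C)=C/CO[Si](c3ccccc3)(c4ccccc4)C(C)(C)C | intermediate
14 | glutaric anhydride (oxane-2,6-dione) | O=C1CCCC(=O)O1 | starting material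
15 | alkenyllithium B*–Li | [Li]C1=CCC[C@@H](C)[C@]1(C)CC/C(C)=C/CO[Si](c2ccccc2)(c3ccccc3)C(C)(C)C | intermediate
16 | 5-oxo-5-B*-pentanoic acid | OC(=O)CCCC(=O)C1=CCC[C@@H](C)[C@]1(C)CC/C(C)=C/CO[Si](c2ccccc2)(c3ccccc3)C(C)(C)C | intermediate
17 | methyl 5-oxo-5-B*-pentanoate | COC(=O)CCCC(=O)C1=CCC[C@@H](C)[C@]1(C)CC/C(C)=C/CO[Si](c2ccccc2)(c3ccccc3)C(C)(C)C | intermediate
18 | methyl (5R)-5-hydroxy-5-B*-pentanoate | COC(=O)CCC[C@@H](O)C1=CCC[C@@H](C)[C@]1(C)CC/C(C)=C/CO[Si](c2ccccc2)(c3ccccc3)C(C)(C)C | intermediate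
19 | (6R)-6-B*-oxan-2-one | O=C1CCC[C@@H](O1)C2=CCC[C@@H](C)[C@]2(C)CC/C(C)=C/CO[Si](c3ccccc3)(c4ccccc4)C(C)(C)C | intermediate
20 | lithium enolate of lactone 19 | [Li]OC1=CCC[C@@H](O1)C2=CCC[C@@H](C)[C@]2(C)CC/C(C)=C/CO[Si](c3ccccc3)(c4ccccc4)C(C)(C)C | intermediate
21 | (3RS,6R)-3-methyl-6-B*-oxan-2-one | CC1CC[C@@H](OC1=O)C2=CCC[C@@H](C)[C@]2(C)CC/C(C)=C/CO[Si](c3ccccc3)(c4ccccc4)C(C)(C)C | intermediate
22 | lithium enolate of lactone 21 | [Li]OC1=C(C)CC[C@@H](O1)C2=CCC[C@@H](C)[C@]2(C)CC/C(C)=C/CO[Si](c3ccccc3)(c4ccccc4)C(C)(C)C | intermediate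
23 | trimethyl{[(2R)-5-methyl-2-B*-3,4-dihydro-2H-pyran-6-yl]oxy}silane | C[Si](C)(C)OC1=C(C)CC[C@@H](O1)C2=CCC[C@@H](C)[C@]2(C)CC/C(C)=C/CO[Si](c3ccccc3)(c4ccccc4)C(C)(C)C | intermediate
24 | trimethylsilyl ester of acid 25 | C[Si](C)(C)OC(=O)[C@@]1(C)CCC=C2[C@H]1CC[C@@H](C)[C@]2(C)CC/C(C)=C/CO[Si](c3ccccc3)(c4ccccc4)C(C)(C)C | intermediate
25 | (1S,5S,6R,8aR)-5-{(3E)-5-[(tert-butyldiphenylsilyl)oxy]-3-methylpent-3-en-1-yl}-1,5,6-trimethyl-1,2,3,5,6,7,8,8a-octahydronaphthalene-1-carboxylic acid | OC(=O)[C@@]1(C)CCC=C2[C@H]1CC[C@@H](C)[C@]2(C)CC/C(C)=C/CO[Si](c3ccccc3)(c4ccccc4)C(C)(C)C | intermediate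
26 | methyl ester of acid 25 | COC(=O)[C@@]1(C)CCC=C2[C@H]1CC[C@@H](C)[C@]2(C)CC/C(C)=C/CO[Si](c3ccccc3)(c4ccccc4)C(C)(C)C | intermediate
27 | methyl (1S,5S,6R,8aR)-5-[(3E)-5-hydroxy-3-methylpent-3-en-1-yl]-1,5,6-trimethyl-1,2,3,5,6,7,8,8a-octahydronaphthalene-1-carboxylate | COC(=O)[C@@]1(C)CCC=C2[C@H]1CC[C@@H](C)[C@]2(C)CC/C(C)=C/CO | intermediate
28 | 3-phenylprop-2-ynoic acid | OC(=O)C#Cc1ccccc1 | starting material
29 | methyl (1S,5S,6R,8aR)-1,5,6-trimethyl-5-{(3E)-3-methyl-5-[(3-phenylprop-2-ynoyl)oxy]pent-3-en-1-yl}-1,2,3,5,6,7,8,8a-octahydronaphthalene-1-carboxylate | COC(=O)[C@@]1(C)CCC=C2[C@H]1CC[C@@H](C)[C@]2(C)CC/C(C)=C/COC(=O)C#Cc3ccccc3 | intermediate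
30 | methyl (1S,5S,6R,8aR)-1,5,6-trimethyl-5-{(3E)-3-methyl-5-[(2Z)-3-phenylprop-2-enoyl]oxypent-3-en-1-yl}-1,2,3,5,6,7,8,8a-octahydronaphthalene-1-carboxylate | COC(=O)[C@@]1(C)CCC=C2[C@H]1CC[C@@H](C)[C@]2(C)CC/C(C)=C/COC(=O)/C=C\c1ccccc1 | target

**Step count**

Total: 16 steps. Longest linear sequence: 16 steps (1 to 30); all other components are commercial.

**Steps most likely to fail**

1. Step 12 (key step). The boat transition state stacks the silyloxy group under the crowded C9 region, so the [3,3] shift may be slower than thermal decay of ketene acetal 23 (desilylation, C-silylation, ionisation of the allylic C1–O bond). The fallback builds ring A by an intermolecular Diels–Alder reaction instead of the ring contraction. It sets out from ketone 11. Addition of CH2=CHMgBr/CeCl3 gives the tertiary vinyl carbinol F1. Syn-dehydration with the Burgess reagent can only go toward C5 and gives the 2-vinylcyclohexene diene F2. Et2AlCl-promoted cycloaddition with methyl methacrylate then forms C4–C5 and C2–C3 together. The substituted diene terminus C5 should bond to the ester-bearing carbon, the ester should sit endo (trans to H5), and the dienophile should approach anti to the pseudoaxial C9 methyl. The adduct would be methyl ester 26, where the route is rejoined.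

2. Step 8. The hindered hydrazone may be converted only partly into alkenyllithium 15, and 15 may be lost to proton transfer from the anhydride or to a second addition to the keto carboxylate. The fallback generates the C10 nucleophile from an enol triflate under chromium mediation. It sets out from ketone 11. KN(SiMe3)2 and PhNTf2 give the enol triflate F3 (only C5 can be enolised). A Nozaki–Hiyama–Kishi coupling (CrCl2, NiCl2 cat., DMF) with methyl 5-oxopentanoate gives the C1-epimeric hydroxy ester F4. Dess–Martin oxidation converges both epimers on keto ester 17, where the route is rejoined.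

3. Step 10. Face selectivity in the reduction of a twisted, hindered enone may be insufficient, or conjugate reduction may compete; any erosion at C1 would pass directly into C4 and C5. The fallback creates C1 in a C–C bond-forming event instead of a reduction. It sets out from alkenyllithium 15 (generated from 13 as in step 8). Transmetallation with EtZnCl gives the mixed alkenyl(ethyl)zinc F5. This adds to methyl 5-oxopentanoate under catalysis by an enantiopure amino alcohol (3-exo-morpholinoisoborneol, the enantiomer that delivers the 1R carbinol), with N,N,N',N'-tetraethylethylenediamine present to sequester lithium salts. The product is hydroxy ester 18, which is lactonised to 19 as in step 10.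

**Further compounds**

F1 | step 12 | (1RS,2S,3R)-2-{(3E)-5-[(tert-butyldiphenylsilyl)oxy]-3-methylpent-3-en-1-yl}-1-ethenyl-2,3-dimethylcyclohexan-1-ol | OC1(C=C)CCC[C@@H](C)[C@]1(C)CC/C(C)=C/CO[Si](c2ccccc2)(c3ccccc3)C(C)(C)C
F2 | step 12 | B*-ethene (1-ethenylcyclohexene diene) | C=CC1=CCC[C@@H](C)[C@]1(C)CC/C(C)=C/CO[Si](c2ccccc2)(c3ccccc3)C(C)(C)C
F3 | step 8 | B* trifluoromethanesulfonate (enol triflate of 11) | FC(F)(F)S(=O)(=O)OC1=CCC[C@@H](C)[C@]1(C)CC/C(C)=C/CO[Si](c2ccccc2)(c3ccccc3)C(C)(C)C
F4 | step 8 | methyl (5RS)-5-hydroxy-5-B*-pentanoate | COC(=O)CCCC(O)C1=CCC[C@@H](C)[C@]1(C)CC/C(C)=C/CO[Si](c2ccccc2)(c3ccccc3)C(C)(C)C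
F5 | step 10 | ethyl(B*)zinc | CC[Zn]C1=CCC[C@@H](C)[C@]1(C)CC/C(C)=C/CO[Si](c2ccccc2)(c3ccccc3)C(C)(C)C
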